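**The questions.** 5 questions stand on 4 flasks, each stopped at 15 min.

the same everywhere: substrate 34 mM

|  | other conformer | catalyst | temperature | remark | time |
|---|---|---|---|---|---|
| south-east | 8.5 mM | 71 µM | −4 °C | run made earlier |  |
| east | 8.5 mM | 110 µM | 21 °C | run made earlier |  |
| south-west | 17 mM | 51 µM | −4 °C | run made earlier |  |
| green | 8.50 mM | 51 µM | 30 °C |  | 15 min |
| red | 8.50 mM | 51 µM | 15 °C |  | 15 min |
| grey | 8.50 mM | 51 µM | −15 °C |  | 15 min |
| amber | 8.50 mM | 51 µM | 0 °C |  | 15 min |

| run | time / min | target / % |
|---|---|---|
| south-east | 4.00 | 16 |
| south-east | 10.0 | 21 |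
| south-east | 15.0 | 18 |
| south-east | 25.0 | 11 |
| south-east | 30.0 | 5 |
| south-east | 50.0 | 2 |
| east | 1.00 | 19 |
| east | 3.00 | 1 |
| east | 5.00 | 0 |
| east | 8.00 | 0 |
| east | 10.0 | 0 |
| east | 15.0 | 0 |
| south-west | 5.00 | 11 |
| south-west | 15.0 | 11 |
| south-west | 20.0 | 10 |
| south-west | 30.0 | 7 |
| south-west | 50.0 | 1 |

(scatter of a reading: 1.5 percentage points)

- the best flask by amount of target, in percent of the substrate and other conformer together charged; "all alike" if 1.5 percentage points covers them all (green / red / grey / amber / all alike)
- amount of target at the end, in percent of the substrate and other conformer together charged, green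
- amount of target at the end, in percent of the substrate and other conformer together charged, red
- amount of target at the end, in percent of the substrate and other conformer together charged, grey
- amount of target at the end, in percent of the substrate and other conformer together charged, amber

- the earlier runs were read with a standard deviation of 1.5 percentage points
- in a conversion other conformer counts as not yet reacted

**The loss.** In the south-east run the target falls from 21% at 10.0 min to 5% at 30.0 min. Read as first-order, that is a constant of 0.0718 min⁻¹. The south-west run stands at the same temperature with 51 µM of catalyst against 71 µM and 17 mM of other conformer against 8.5 mM, yet it reads 0.0685 min⁻¹. So I treat this fall, as a working reading, as independent of both charges. The east run gives 1.47 min⁻¹ at 21 °C, roughly, since its second reading lies within the scatter of zero. The two constants give an activation energy, as a reading, of 79.6 kJ mol⁻¹.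

**One number.** I fold time and temperature into N, a Damköhler number: the flask's time divided by the target's lifetime at its temperature. For amber N = 1.81. Grey has 0.237, red 11.2 and green 58.0, so grey has the lowest.

I then read south-east at equal N. Grey maps to 3.30 min, near the reading of 16% at 4.00 min. Amber maps to 25.2 min, near 11% at 25.0 min. Red and green map beyond the last reading, which is 2%. I commit to grey.

**The test.** Equal N does not give equal target here. South-east reads 18% at 15.0 min and south-west reads 11% at 15.0 min, at equal N. Their charges differ in catalyst and in other conformer, and N holds neither. The 4 flasks carry 51 µM of catalyst, less than south-east's 71 µM, so my mapped readings are rough.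

**The forecast.** It gives 0% for green, 1.5% for red, 15% for grey and 18% for amber, and it names amber: "I therefore scale time by catalyst and temperature, using south-east as the master curve". On amber my reckoning gives 11% and I name grey, so we differ there.

**The result.** The best flask is grey, with 16.0% of target, against 9.63% in amber, 0.0642% in red and 0% in green.

    substrate ⇌ other conformer (K = 1.10, k = 0.00440 s⁻¹, Ea = 76.0 kJ mol⁻¹, ΔH = −29.0 kJ mol⁻¹)
    substrate + catalyst → catalyst + target (k = 40.0 M⁻¹ s⁻¹, Ea = 48.0 kJ mol⁻¹)
    catalyst + other conformer → catalyst + isomer of the product (k = 88.0 M⁻¹ s⁻¹, Ea = 37.0 kJ mol⁻¹)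
    substrate ⇌ dormant form (K = 0.480, k = 0.00740 s⁻¹, Ea = 73.0 kJ mol⁻¹, ΔH = −79.0 kJ mol⁻¹)
    target → over-reaction product (k = 0.00250 s⁻¹, Ea = 81.0 kJ mol⁻¹)
    (constants at 0 °C)

**A neighbour.** Amber, with N of 1.81, holds 27.2% of over-reaction product at 15.0 min, and grey holds 3.14%. A repeat of green at 5 °C has N = 3.40. That maps to south-east at 47.4 min, close to the reading of 2% at 50.0 min. That neighbour holds 3.38% of target.

All runs stem from a simulated flask from invented constants; noise was put on by code.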